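**Strategy.** The route rests on one disconnection: the cyclobutane is made by an intramolecular [2+2] photocycloaddition of an acyclic 1,6-diene. The feature used is that, on the four-membered ring, the ester carbon on the quaternary C(CH3) and the first side-chain CH2 on the neighbouring CH are cis; with one CH2 between them they form a temporary cyclopentane-1,3-diol. Triplet sensitization of the syn-diol diene (trisubstituted styrene plus E-enoate) closes the cyclobutane last and sets its four stereocentres from two carbinol centres. A Grob fragmentation then opens the cyclopentane to formyl and vinyl groups, which become the carboxyl group and the enoate side chain. Three successive Mitsunobu esterifications with 6-epi-incarvilline, one per unmasked carboxyl group, finish.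

Key step: step 12

Remark on the chemistry: the alcohol prepared is the 6S epimer of the target's alcohol unit (6-epi-incarvilline, 12), because each of the three ester bonds is made with Mitsunobu inversion. TBS = tert-butyldimethylsilyl; Ar = 4-(TBS-oxy)-3-methoxyphenyl; Inc = (4R,4aS,6R,7S,7aR)-2,4,7-trimethyloctahydro-1H-cyclopenta[c]pyridin-6-yl. For compounds 28–32 the cyclobutane carbons keep the numbering of 27 (C1 quaternary, C2 aryl, C3 ring carboxyl, C4 side chain).

**Alcohol fragment (steps 1–6)**

Step 1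
Reactants: 1 (S)-4-(TBS-oxy)cyclopent-2-en-1-one
Product: 3 (2R,3S,4S)-4-(TBS-oxy)-2-(hydroxymethyl)-3-methylcyclopentan-1-one, via lithium enolate 2 (not isolated)
Conditions: Me2CuLi, Et2O, −78 °C; then CH2O (gas), −78 to −40 °C; aq NH4Cl
Reagents that add atoms: lithium dimethylcuprate, [Li+].C[Cu-]C; formaldehyde, C=O
Why: Three-component coupling (cuprate conjugate addition, then aldol trapping of the enolate): the methyl group should add anti to the silyloxy group and formaldehyde anti to the new methyl group, giving the 2,3-trans-3,4-trans ketone.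

Step 2
Reactants: 3 hydroxymethyl ketone; 4 N-methylprop-2-en-1-amine
Product: 7 (2R,3S,4S)-4-(TBS-oxy)-3-methyl-2-{[methyl(prop-2-en-1-yl)amino]methyl}cyclopentan-1-one, via mesylate 5 (not isolated), via exo-methylene ketone 6 (not isolated)
Conditions: MsCl, Et3N, CH2Cl2, 0 °C; then 4, 0 °C to rt
Reagents that add atoms: none
Why: Mesylation and E1cB elimination give the exo-methylene ketone, and aza-Michael addition of the amine followed by protonation of the equilibrating α-centre should place the aminomethyl group trans to the 3-methyl group.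

Step 3
Reactants: 7 amino ketone
Product: 9 (3R,4S,5R)-3-(TBS-oxy)-4-methyl-5-{[methyl(prop-2-en-1-yl)amino]methyl}cyclopent-1-en-1-yl trifluoromethanesulfonate, via potassium enolate 8 (not isolated)
Conditions: KN(SiMe3)2, THF, −78 °C; then N-(5-chloropyridin-2-yl)triflimide, −78 °C
Reagents that add atoms: N-(5-chloropyridin-2-yl)-1,1,1-trifluoro-N-[(trifluoromethyl)sulfonyl]methanesulfonamide, O=S(=O)(N(c1ccc(Cl)cn1)S(=O)(=O)C(F)(F)F)C(F)(F)F
Why: Kinetic deprotonation at the unsubstituted α-CH2 and O-sulfonylation of the enolate (enol triflate formation) at −78 °C, where β-elimination of the silyloxy group is slow, should give the less substituted enol triflate.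

Step 4
Reactants: 9 enol triflate
Product: 10 (4R,6R,7S,7aS)-6-(TBS-oxy)-2,4,7-trimethyl-2,3,4,6,7,7a-hexahydro-1H-cyclopenta[c]pyridine
Conditions: Pd(OAc)2 (10 mol %), PPh3 (20 mol %), HCO2Na, DMF, 80 °C
Reagents that add atoms: none
Why: Reductive Heck cyclization: oxidative addition, 6-exo-trig carbopalladation of the N-allyl group and formate reduction of the alkylpalladium close the piperidine ring, and a chair-like transition state with the forming CH2Pd group pseudo-equatorial (cis-1,3 to the C7a substituent) should set C4 as R.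

Step 5
Reactants: 10 bicyclic alkene
Product: 11 (4R,4aS,6S,7S,7aR)-6-(TBS-oxy)-2,4,7-trimethyloctahydro-1H-cyclopenta[c]pyridine
Conditions: H2 (1 atm), PtO2, EtOAc, rt
Reagents that add atoms: none
Why: Heterogeneous catalytic hydrogenation should deliver hydrogen to the face opposite the allylic silyloxy group and the C4 methyl group, setting C4a and the cis ring fusion.

Step 6
Reactants: 11 silyl ether
Product: 12 (4R,4aS,6S,7S,7aR)-2,4,7-trimethyloctahydro-1H-cyclopenta[c]pyridin-6-ol (6-epi-incarvilline)
Conditions: Bu4NF, THF, rt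
Reagents that add atoms: none
Why: Fluoride-mediated desilylation frees the 6S alcohol without touching any stereocentre.

**Side-chain electrophile (step 7)**

Step 7
Reactants: 13 tert-butyl 3-oxobutanoate
Product: 14 tert-butyl (2E)-3-{[(trifluoromethyl)sulfonyl]oxy}but-2-enoate
Conditions: Tf2O, aq Me4NOH, toluene, 5 °C
Reagents that add atoms: trifluoromethanesulfonic anhydride, O=S(=O)(OS(=O)(=O)C(F)(F)F)C(F)(F)F
Why: O-Triflation of the β-keto ester enolate with the non-chelating tetramethylammonium counter-ion (stereoselective enol triflate formation) should give the E isomer, which fixes the geometry of the side-chain alkene made in step 16; the tert-butyl ester is chosen to be orthogonal to the ring ethyl ester.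

**Core (steps 8–21)**

Step 8
Reactants: 15 vanillin
Product: 16 4-(TBS-oxy)-3-methoxybenzaldehyde
Conditions: TBSCl, imidazole, DMF, rt
Reagents that add atoms: tert-butyldimethylsilyl chloride, CC(C)(C)[Si](C)(C)Cl
Why: Silylation of the phenol (silyl ether protection) masks it against the oxidant of step 15 and is removed by the hydroxide of step 18.

Step 9
Reactants: 16 aldehyde; 17 3-(triphenyl-λ5-phosphanylidene)butan-2-one
Product: 18 (3E)-4-Ar-3-methylbut-3-en-2-one
Conditions: toluene, 110 °C
Reagents that add atoms: none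
Why: Wittig reaction of a stabilized ylide should give the E-trisubstituted enone with the aryl group cis to the methyl group.

Step 10
Reactants: 18 enone; 19 ethyl (2E)-4-oxobut-2-enoate
Product: 20 ethyl (2E,4S,7E)-8-Ar-4-hydroxy-7-methyl-6-oxoocta-2,7-dienoate
Conditions: Et2Zn (10 mol %), (R,R)-ProPhenol ligand (5 mol %), 4 Å MS, THF, −20 °C
Reagents that add atoms: none
Why: Direct asymmetric aldol reaction under dinuclear zinc–ProPhenol catalysis: the ketone can enolize only at its methyl group, the aldehyde is not enolizable, and the (R,R)-ligand should direct the zinc enolate to the Si face of the aldehyde, setting C4 as S.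

Step 11
Reactants: 20 β-hydroxy enone
Product: 21 ethyl (2E,4S,6R,7E)-8-Ar-4,6-dihydroxy-7-methylocta-2,7-dienoate
Conditions: Et2BOMe, THF/MeOH 4:1, −78 °C; NaBH4; then MeOH evaporation
Reagents that add atoms: none
Why: Narasaka–Prasad reduction: hydride adds axially to the six-membered boron chelate of the β-hydroxy ketone, in a 1,2 sense on the enone, which should set C6 as R (syn-1,3-diol).

Step 12
Reactants: 21 syn-diol diene
Product: 22 ethyl (1R,2R,4S,5S,6R,7R)-7-Ar-2,4-dihydroxy-1-methylbicyclo[3.2.0]heptane-6-carboxylate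
Conditions: Ir(dFppy)3 [fac-tris(2-(2,4-difluorophenyl)pyridinato)iridium] (1 mol %), degassed MeCN (0.01 M), 427 nm LEDs, 25 °C
Reagents that add atoms: none
Why: Triplet energy transfer from the excited iridium sensitizer to the styrene (the only chromophore with a low enough triplet energy) gives a 1,2-biradical whose carbon C7 adds to enoate carbon C3 in a 5-exo-trig radical cyclization, leaving a benzylic/α-ester 1,4-biradical that closes the C2–C8 bond after intersystem crossing; the closest known reaction type is the visible-light sensitized intramolecular styrene–alkene [2+2] photocycloaddition of 1,6-dienes to bicyclo[3.2.0]heptanes. The cyclopentane is thus closed by 5-exo radical addition and the cyclobutane by 1,4-biradical recombination, and the three-atom tether forces a cis ring fusion, which fixes the quaternary C1 (methyl) against C5. The face of addition is set by the two carbinol centres: in the chair-like 5-exo transition state both allylic hydroxyls sit pseudo-equatorial and end exo, trans to the new ring bond, and the syn-1,3-diol is the matched case in which both act in the same sense. At C7 the aryl group and at C6 the ester should take the exo positions on the convex face when the biradical collapses, since the endo positions point under the cyclopentane ring; this holds even if the styrene isomerizes E/Z beforehand, because both radical centres can rotate. The step needs chemoselective sensitization, straight rather than crossed closure and exo selectivity at C6/C7, which are secured by the triplet-energy gap, by the 1,6-diene tether and by the bicyclic shape, the C6 ester being the least certain.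

Step 13
Reactants: 22 bicyclic diol
Product: 23 ethyl (1R,2R,4S,5S,6R,7R)-7-Ar-2-hydroxy-4-[(methanesulfonyl)oxy]-1-methylbicyclo[3.2.0]heptane-6-carboxylate
Conditions: MsCl (1.05 equiv), Et3N, CH2Cl2, −40 °C
Reagents that add atoms: methanesulfonyl chloride, CS(=O)(=O)Cl
Why: Selective O-sulfonylation: the C4 hydroxyl is flanked by a CH2 and a CH, whereas the C2 hydroxyl is neopentyl (next to the quaternary bridgehead), so one equivalent of MsCl should mesylate C4 only.

Step 14
Reactants: 23 monomesylate
Product: 24 ethyl (1S,2R,3S,4S)-2-Ar-4-ethenyl-3-formyl-3-methylcyclobutane-1-carboxylate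
Conditions: KN(SiMe3)2 (1.05 equiv), THF, −78 to 0 °C
Reagents that add atoms: none
Why: Grob fragmentation: in the cis-1,3-diequatorial arrangement the C2–C3 bond is anti-periplanar to the C4–OMs bond, so the C2 alkoxide should collapse to the aldehyde with loss of mesylate and formation of the vinyl group, the cis relationship ruling out oxetane formation and the four cyclobutane stereocentres staying untouched.

Step 15
Reactants: 24 aldehyde
Product: 25 (1S,2R,3S,4S)-2-Ar-3-(ethoxycarbonyl)-4-ethenyl-1-methylcyclobutane-1-carboxylic acid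
Conditions: NaClO2, NaH2PO4, 2-methylbut-2-ene, t-BuOH/H2O, 0 °C to rt
Reagents that add atoms: sodium chlorite, [Na+].[O-]Cl=O
Why: Pinnick oxidation converts the non-enolizable neopentyl aldehyde into the acid without affecting the vinyl group, the aryl silyl ether or the stereocentre α to the ester.

Step 16
Reactants: 25 vinyl acid; 14 (E)-enol triflate
Product: 27 (1S,2R,3S,4S)-2-Ar-4-[(3E)-5-tert-butoxy-3-methyl-5-oxopent-3-en-1-yl]-3-(ethoxycarbonyl)-1-methylcyclobutane-1-carboxylic acid, via alkylborane 26 (not isolated)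
Conditions: 9-BBN dimer (2.6 equiv B–H), THF, 0 °C to rt; then 14, PdCl2(dppf) [dichloro(1,1′-bis(diphenylphosphino)ferrocene)palladium] (5 mol %), AsPh3, aq K3PO4, DMF, rt
Reagents that add atoms: none
Why: Anti-Markovnikov hydroboration of the vinyl group and B-alkyl Suzuki–Miyaura coupling with the enol triflate, which proceeds with retention of alkene geometry, should give the E-trisubstituted tert-butyl enoate; the free acid is carried as its acyloxyborane.

Step 17
Reactants: 27 quaternary acid; 12 6-epi-incarvilline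
Product: 28 Inc (1S,2R,3S,4S)-2-Ar-4-[(3E)-5-tert-butoxy-3-methyl-5-oxopent-3-en-1-yl]-3-(ethoxycarbonyl)-1-methylcyclobutane-1-carboxylate
Conditions: 12 (1.3 equiv), PPh3, DIAD, THF, 0 °C to rt
Reagents that add atoms: none
Why: Mitsunobu esterification: the only free carboxylate displaces the phosphonium-activated 6S alcohol by SN2 with inversion to give the 6R ester, a mode that tolerates the hindered quaternary acid because the new bond is formed at the alcohol carbon and not at the carbonyl carbon, while the two other esters and the silyl ether are inert.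

Step 18
Reactants: 28 mono-Inc ester
Product: 29 C3 carboxylic acid of 28 with free phenol (C1 Inc ester and side-chain tert-butyl ester kept; ring centres 1S,2R,3S,4S)
Conditions: LiOH, THF/MeOH/H2O, 0 °C to rt; then aq HCl to pH 6
Reagents that add atoms: lithium hydroxide, [Li+].[OH-]
Why: Saponification: hydroxide should cleave only the ethyl ester, since the tert-butyl enoate and the neopentyl-type Inc ester on the quaternary carbon resist attack, and it also removes the aryl silyl ether; the low temperature should avoid epimerization α to the ring carboxyl.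

Step 19
Reactants: 29 C3 acid; 12 6-epi-incarvilline
Product: 30 C1,C3-bis-Inc ester with side-chain tert-butyl ester and free phenol (ring centres 1S,2R,3S,4S)
Conditions: 12 (1.3 equiv), PPh3, DIAD, THF, 0 °C to rt
Reagents that add atoms: none
Why: Mitsunobu esterification with inversion at C6 of 12: the carboxyl group, far more acidic than the phenol, is the pronucleophile that protonates the betaine and is alkylated, so the free phenol should stay untouched.

Step 20
Reactants: 30 bis-Inc ester
Product: 31 C1,C3-bis-Inc ester with side chain (3E)-4-carboxy-3-methylbut-3-en-1-yl and free phenol (ring centres 1S,2R,3S,4S)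
Conditions: CF3CO2H/CH2Cl2 1:4, Et3SiH (3 equiv), 0 °C to rt; then aq NaHCO3 to pH 7
Reagents that add atoms: none
Why: Acidolysis of the tert-butyl ester (loss of the tert-butyl cation, which Et3SiH reduces to isobutane so that the electron-rich phenol ring is not alkylated) frees the enoic acid, while the secondary alkyl esters, the protonated amines and the electron-poor trisubstituted alkene should be inert.

Step 21
Reactants: 31 enoic acid; 12 6-epi-incarvilline
Product: 32 target, tris-Inc ester of (1S,2R,3S,4S)-4-[(3E)-4-carboxy-3-methylbut-3-en-1-yl]-2-(4-hydroxy-3-methoxyphenyl)-1-methylcyclobutane-1,3-dicarboxylic acid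
Conditions: 12 (1.3 equiv), PPh3, DIAD, THF, 0 °C to rt
Reagents that add atoms: none
Why: Third Mitsunobu esterification, again with inversion of the 6S alcohol to the 6R ester and with the carboxyl group reacting in preference to the phenol, completes the triester without touching the E-alkene.

**Compound list**

1 | (S)-4-[(tert-butyldimethylsilyl)oxy]cyclopent-2-en-1-one | CC(C)(C)[Si](C)(C)O[C@H]1CC(=O)C=C1 | starting material
2 | lithium (3S,4S)-4-[(tert-butyldimethylsilyl)oxy]-3-methylcyclopent-1-en-1-olate | CC(C)(C)[Si](C)(C)O[C@H]1CC(O[Li])=C[C@@H]1C | intermediate (not isolated)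
3 | (2R,3S,4S)-4-[(tert-butyldimethylsilyl)oxy]-2-(hydroxymethyl)-3-methylcyclopentan-1-one | CC(C)(C)[Si](C)(C)O[C@H]1CC(=O)[C@@H](CO)[C@@H]1C | intermediate
4 | N-methylprop-2-en-1-amine | CNCC=C | starting material
5 | [(1R,2S,3S)-3-[(tert-butyldimethylsilyl)oxy]-2-methyl-5-oxocyclopentyl]methyl methanesulfonate | CC(C)(C)[Si](C)(C)O[C@H]1CC(=O)[C@@H](COS(C)(=O)=O)[C@@H]1C | intermediate (not isolated)
6 | (3S,4S)-4-[(tert-butyldimethylsilyl)oxy]-3-methyl-2-methylidenecyclopentan-1-one | CC(C)(C)[Si](C)(C)O[C@H]1CC(=O)C(=C)[C@@H]1C | intermediate (not isolated)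
7 | (2R,3S,4S)-4-[(tert-butyldimethylsilyl)oxy]-3-methyl-2-{[methyl(prop-2-en-1-yl)amino]methyl}cyclopentan-1-one | CC(C)(C)[Si](C)(C)O[C@H]1CC(=O)[C@@H](CN(C)CC=C)[C@@H]1C | intermediate
8 | potassium (3R,4S,5R)-3-[(tert-butyldimethylsilyl)oxy]-4-methyl-5-{[methyl(prop-2-en-1-yl)amino]methyl}cyclopent-1-en-1-olate | CC(C)(C)[Si](C)(C)O[C@H]1C=C(O[K])[C@@H](CN(C)CC=C)[C@@H]1C | intermediate (not isolated)
9 | (3R,4S,5R)-3-[(tert-butyldimethylsilyl)oxy]-4-methyl-5-{[methyl(prop-2-en-1-yl)amino]methyl}cyclopent-1-en-1-yl trifluoromethanesulfonate | CC(C)(C)[Si](C)(C)O[C@H]1C=C(OS(=O)(=O)C(F)(F)F)[C@@H](CN(C)CC=C)[C@@H]1C | intermediate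
10 | (4R,6R,7S,7aS)-6-[(tert-butyldimethylsilyl)oxy]-2,4,7-trimethyl-2,3,4,6,7,7a-hexahydro-1H-cyclopenta[c]pyridine | CC(C)(C)[Si](C)(C)O[C@H]1C=C2[C@@H](CN(C)C[C@@H]2C)[C@@H]1C | intermediate
11 | (4R,4aS,6S,7S,7aR)-6-[(tert-butyldimethylsilyl)oxy]-2,4,7-trimethyloctahydro-1H-cyclopenta[c]pyridine | CC(C)(C)[Si](C)(C)O[C@H]1C[C@@H]2[C@@H](CN(C)C[C@@H]2C)[C@@H]1C | intermediate
12 | (4R,4aS,6S,7S,7aR)-2,4,7-trimethyloctahydro-1H-cyclopenta[c]pyridin-6-ol (6-epi-incarvilline) | O[C@H]1C[C@@H]2[C@@H](CN(C)C[C@@H]2C)[C@@H]1C | intermediate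
13 | tert-butyl 3-oxobutanoate | CC(=O)CC(=O)OC(C)(C)C | starting material
14 | tert-butyl (2E)-3-{[(trifluoromethyl)sulfonyl]oxy}but-2-enoate | CC(C)(C)OC(=O)/C=C(\C)OS(=O)(=O)C(F)(F)F | intermediate
15 | vanillin (4-hydroxy-3-methoxybenzaldehyde) | COc1cc(C=O)ccc1O | starting material
16 | 4-[(tert-butyldimethylsilyl)oxy]-3-methoxybenzaldehyde | COc1cc(C=O)ccc1O[Si](C)(C)C(C)(C)C | intermediate
17 | 3-(triphenyl-λ5-phosphanylidene)butan-2-one | CC(=O)C(C)=P(c1ccccc1)(c1ccccc1)c1ccccc1 | starting material
18 | (3E)-4-{4-[(tert-butyldimethylsilyl)oxy]-3-methoxyphenyl}-3-methylbut-3-en-2-one | COc1cc(/C=C(\C)C(C)=O)ccc1O[Si](C)(C)C(C)(C)C | intermediate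
19 | ethyl (2E)-4-oxobut-2-enoate | CCOC(=O)/C=C/C=O | starting material
20 | ethyl (2E,4S,7E)-8-{4-[(tert-butyldimethylsilyl)oxy]-3-methoxyphenyl}-4-hydroxy-7-methyl-6-oxoocta-2,7-dienoate | CCOC(=O)/C=C/[C@@H](O)CC(=O)/C(C)=C/c1ccc(O[Si](C)(C)C(C)(C)C)c(OC)c1 | intermediate
21 | ethyl (2E,4S,6R,7E)-8-{4-[(tert-butyldimethylsilyl)oxy]-3-methoxyphenyl}-4,6-dihydroxy-7-methylocta-2,7-dienoate | CCOC(=O)/C=C/[C@@H](O)C[C@@H](O)/C(C)=C/c1ccc(O[Si](C)(C)C(C)(C)C)c(OC)c1 | intermediate
22 | ethyl (1R,2R,4S,5S,6R,7R)-7-{4-[(tert-butyldimethylsilyl)oxy]-3-methoxyphenyl}-2,4-dihydroxy-1-methylbicyclo[3.2.0]heptane-6-carboxylate | COc1cc([C@H]2[C@@H](C(=O)OCC)[C@H]([C@@H](O)C[C@H]3O)[C@@]23C)ccc1O[Si](C)(C)C(C)(C)C | intermediate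
23 | ethyl (1R,2R,4S,5S,6R,7R)-7-{4-[(tert-butyldimethylsilyl)oxy]-3-methoxyphenyl}-2-hydroxy-4-[(methanesulfonyl)oxy]-1-methylbicyclo[3.2.0]heptane-6-carboxylate | COc1cc([C@H]2[C@@H](C(=O)OCC)[C@H]([C@@H](OS(C)(=O)=O)C[C@H]3O)[C@@]23C)ccc1O[Si](C)(C)C(C)(C)C | intermediate
24 | ethyl (1S,2R,3S,4S)-2-{4-[(tert-butyldimethylsilyl)oxy]-3-methoxyphenyl}-4-ethenyl-3-formyl-3-methylcyclobutane-1-carboxylate | COc1cc([C@H]2[C@@H](C(=O)OCC)[C@H](C=C)[C@]2(C)C=O)ccc1O[Si](C)(C)C(C)(C)C | intermediate
25 | (1S,2R,3S,4S)-2-{4-[(tert-butyldimethylsilyl)oxy]-3-methoxyphenyl}-3-(ethoxycarbonyl)-4-ethenyl-1-methylcyclobutane-1-carboxylic acid | COc1cc([C@H]2[C@@H](C(=O)OCC)[C@H](C=C)[C@]2(C)C(=O)O)ccc1O[Si](C)(C)C(C)(C)C | intermediate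
26 | B-alkyl-9-borabicyclo[3.3.1]nonane from 25 (side chain CH2CH2–B, ring carboxyl held as its 9-BBN acyloxyborane; ring stereocentres as in 25) | COc1cc([C@H]2[C@@H](C(=O)OCC)[C@H](CCB3C4CCCC3CCC4)[C@]2(C)C(=O)OB2C3CCCC2CCC3)ccc1O[Si](C)(C)C(C)(C)C | intermediate (not isolated)
27 | (1S,2R,3S,4S)-2-{4-[(tert-butyldimethylsilyl)oxy]-3-methoxyphenyl}-4-[(3E)-5-tert-butoxy-3-methyl-5-oxopent-3-en-1-yl]-3-(ethoxycarbonyl)-1-methylcyclobutane-1-carboxylic acid | COc1cc([C@H]2[C@@H](C(=O)OCC)[C@H](CC/C(C)=C/C(=O)OC(C)(C)C)[C@]2(C)C(=O)O)ccc1O[Si](C)(C)C(C)(C)C | intermediate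
28 | (4R,4aS,6R,7S,7aR)-2,4,7-trimethyloctahydro-1H-cyclopenta[c]pyridin-6-yl (1S,2R,3S,4S)-2-{4-[(tert-butyldimethylsilyl)oxy]-3-methoxyphenyl}-4-[(3E)-5-tert-butoxy-3-methyl-5-oxopent-3-en-1-yl]-3-(ethoxycarbonyl)-1-methylcyclobutane-1-carboxylate | COc1cc([C@H]2[C@@H](C(=O)OCC)[C@H](CC/C(C)=C/C(=O)OC(C)(C)C)[C@]2(C)C(=O)O[C@@H]2C[C@@H]3[C@@H](CN(C)C[C@@H]3C)[C@@H]2C)ccc1O[Si](C)(C)C(C)(C)C | intermediate
29 | C3 carboxylic acid of 28 with free phenol: ring ethyl ester hydrolysed and silyl ether removed, C1 Inc ester and side-chain tert-butyl ester kept (ring centres 1S,2R,3S,4S in the numbering of 27) | COc1cc([C@H]2[C@@H](C(=O)O)[C@H](CC/C(C)=C/C(=O)OC(C)(C)C)[C@]2(C)C(=O)O[C@@H]2C[C@@H]3[C@@H](CN(C)C[C@@H]3C)[C@@H]2C)ccc1O | intermediate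
30 | C1,C3-bis-Inc ester: both ring carboxyl groups esterified with the (4R,4aS,6R,7S,7aR)-2,4,7-trimethyloctahydro-1H-cyclopenta[c]pyridin-6-yl group, side-chain tert-butyl (E)-enoate, free phenol (ring centres 1S,2R,3S,4S in the numbering of 27) | COc1cc([C@H]2[C@@H](C(=O)O[C@@H]3C[C@@H]4[C@@H](CN(C)C[C@@H]4C)[C@@H]3C)[C@H](CC/C(C)=C/C(=O)OC(C)(C)C)[C@]2(C)C(=O)O[C@@H]2C[C@@H]3[C@@H](CN(C)C[C@@H]3C)[C@@H]2C)ccc1O | intermediate
31 | C1,C3-bis-Inc ester with side chain (3E)-4-carboxy-3-methylbut-3-en-1-yl and free phenol (ring centres 1S,2R,3S,4S in the numbering of 27) | COc1cc([C@H]2[C@@H](C(=O)O[C@@H]3C[C@@H]4[C@@H](CN(C)C[C@@H]4C)[C@@H]3C)[C@H](CC/C(C)=C/C(=O)O)[C@]2(C)C(=O)O[C@@H]2C[C@@H]3[C@@H](CN(C)C[C@@H]3C)[C@@H]2C)ccc1O | intermediate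
32 | CNP0251577.3: tris[(4R,4aS,6R,7S,7aR)-2,4,7-trimethyloctahydro-1H-cyclopenta[c]pyridin-6-yl] ester of (1S,2R,3S,4S)-4-[(3E)-4-carboxy-3-methylbut-3-en-1-yl]-2-(4-hydroxy-3-methoxyphenyl)-1-methylcyclobutane-1,3-dicarboxylic acid | COc1cc([C@H]2[C@@H](C(=O)O[C@@H]3C[C@@H]4[C@@H](CN(C)C[C@@H]4C)[C@@H]3C)[C@H](CC/C(C)=C/C(=O)O[C@@H]3C[C@@H]4[C@@H](CN(C)C[C@@H]4C)[C@@H]3C)[C@]2(C)C(=O)O[C@@H]2C[C@@H]3[C@@H](CN(C)C[C@@H]3C)[C@@H]2C)ccc1O | target

**Totals.** Total step count: 21. Longest linear sequence: 14 steps (steps 8–21, from vanillin 15).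

**Steps most likely to fail**

Step 12. What may go wrong: energy transfer to the electron-rich styrene may lose out to electron transfer or unproductive E/Z cycling, or the 1,4-biradical may collapse with poor exo selectivity at the ester-bearing carbon. Fallback: the cycloaddition is moved one step back and run on a different chromophore. Hydroxy enone 20 is irradiated directly (366 nm, MeCN) as a 1,6-dien-3-one, the 4-hydroxyl alone steering the 5-exo closure, to give bicyclic hydroxy ketone F1; any endo ester can be equilibrated with DBU at this stage. NaBH4 then adds hydride to the convex face to give the 2-epimeric diol F2. Its less hindered 4-hydroxyl is mesylated to give mesylate F3, and KN(SiMe3)2 triggers the Grob fragmentation, which should outrun oxetane closure because it relieves the strain of the fused rings. The sequence rejoins the route at aldehyde 24.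

Step 13. What may go wrong: sulfonylation may fail to discriminate between the two secondary hydroxyls, so that the wrong or both oxygens are activated and the fragmentation runs in the wrong direction or not at all. Fallback: the leaving group is installed by a substitution that the neopentyl C2 carbinol cannot undergo. Diol 22 is treated with PPh3, I2 and imidazole (toluene, 60 °C) to give, with inversion at C4 only, iodo alcohol F4. KN(SiMe3)2 then induces the same fragmentation with iodide as leaving group, returning to the route at aldehyde 24.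

Step 17. What may go wrong: the activated alcohol may eliminate or be consumed before the hindered, weakly nucleophilic quaternary carboxylate attacks it. Fallback: the ester is made by acyl activation with retention at the alcohol carbon instead of by alkylation of the carboxylate. Alcohol 12 is first inverted by Mitsunobu reaction with the small, acidic 4-nitrobenzoic acid (PPh3, DIAD, THF) to give the 6R 4-nitrobenzoate F5, and methanolysis (K2CO3, MeOH) frees the 6R alcohol incarvilline F6. Acid 27 is converted with 1-chloro-N,N,2-trimethylprop-1-en-1-amine (CH2Cl2, 0 °C), a neutral reagent that spares the tert-butyl ester and the silyl ether, into the acid chloride F7. This acylates F6 (DMAP, Et3N, CH2Cl2, 40 °C) and the sequence comes back to the route at ester 28.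

**Further compounds**

F1 | step 12 | ethyl (1R,4S,5S,6R,7R)-7-{4-[(tert-butyldimethylsilyl)oxy]-3-methoxyphenyl}-4-hydroxy-1-methyl-2-oxobicyclo[3.2.0]heptane-6-carboxylate | COc1cc([C@H]2[C@@H](C(=O)OCC)[C@H]([C@@H](O)CC3=O)[C@@]23C)ccc1O[Si](C)(C)C(C)(C)C
F2 | step 12 | ethyl (1R,2S,4S,5S,6R,7R)-7-{4-[(tert-butyldimethylsilyl)oxy]-3-methoxyphenyl}-2,4-dihydroxy-1-methylbicyclo[3.2.0]heptane-6-carboxylate | COc1cc([C@H]2[C@@H](C(=O)OCC)[C@H]([C@@H](O)C[C@@H]3O)[C@@]23C)ccc1O[Si](C)(C)C(C)(C)C
F3 | step 12 | ethyl (1R,2S,4S,5S,6R,7R)-7-{4-[(tert-butyldimethylsilyl)oxy]-3-methoxyphenyl}-2-hydroxy-4-[(methanesulfonyl)oxy]-1-methylbicyclo[3.2.0]heptane-6-carboxylate | COc1cc([C@H]2[C@@H](C(=O)OCC)[C@H]([C@@H](OS(C)(=O)=O)C[C@@H]3O)[C@@]23C)ccc1O[Si](C)(C)C(C)(C)C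
F4 | step 13 | ethyl (1R,2R,4R,5S,6R,7R)-7-{4-[(tert-butyldimethylsilyl)oxy]-3-methoxyphenyl}-2-hydroxy-4-iodo-1-methylbicyclo[3.2.0]heptane-6-carboxylate | COc1cc([C@H]2[C@@H](C(=O)OCC)[C@H]([C@H](I)C[C@H]3O)[C@@]23C)ccc1O[Si](C)(C)C(C)(C)C
F5 | step 17 | (4R,4aS,6R,7S,7aR)-2,4,7-trimethyloctahydro-1H-cyclopenta[c]pyridin-6-yl 4-nitrobenzoate | O=C(O[C@@H]1C[C@@H]2[C@@H](CN(C)C[C@@H]2C)[C@@H]1C)c1ccc(cc1)[N+](=O)[O-]
F6 | step 17 | (4R,4aS,6R,7S,7aR)-2,4,7-trimethyloctahydro-1H-cyclopenta[c]pyridin-6-ol (incarvilline) | O[C@@H]1C[C@@H]2[C@@H](CN(C)C[C@@H]2C)[C@@H]1C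
F7 | step 17 | acid chloride of 27 (C1 carboxyl as COCl; ring stereocentres as in 27) | COc1cc([C@H]2[C@@H](C(=O)OCC)[C@H](CC/C(C)=C/C(=O)OC(C)(C)C)[C@]2(C)C(=O)Cl)ccc1O[Si](C)(C)C(C)(C)C
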